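**Plan**

- Retrosynthesis: remove the acetate, the 8,9-epoxide oxygen and the isovalerate; cut C4–C5 (retro-aldol, opens ring A); rejoin C7–C10 and cut C7–C8 and C9–C10 (fragmentation, then enone–allene [2+2]), which contracts the seven-membered ring to a cyclopentenone and releases allene (C8, C9, C14).
- Enabling feature: the C-6 and C-10 oxygens sit 1,5 to each other across C7–C8–C9 of the seven-membered ring, so C6–C7–C10 is a masked cyclopentane-1,3-dione and C8–C9 a two-carbon insert; the C4-hydroxyl and a C-6 ketone form an aldol pair.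
- Forward: cyclopentenone 1 → quaternary C-1 by two anti conjugate additions → 3-silyloxy enone 9 → cyclobutane by [2+2] with allene → retro-aldol to the cycloheptanedione → aldol closure of five-membered ring A → redox and acylation end game.
- Stereochemistry: C-1 from the silyloxy stereocentre of commercial (R)-1 (a relay centre, erased later); C-4/C-5 from a thermodynamically controlled aldol; C-6 by hydroxyl-directed hydride delivery; C-10 by α-face hydride attack then Mitsunobu inversion; C-8/C-9 by hydroxyl-directed epoxidation.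

Key step: step 5

Remark: locants C-1 to C-15 and α/β follow daucane numbering (C-1 = ring-fusion carbon bearing the angular methyl C-15, taken as β; C-4 = isopropyl carbinol; C-5 = ring-fusion CH; C-6 to C-10 around the seven-membered ring; C-14 = methyl on C-8). TBS = tert-butyldimethylsilyl, TMS = trimethylsilyl.

Remark: stereocentres that are erased later are carried as mixtures; the SMILES show one representative (ring fusion of 11–14) or leave the centre open (oxirane carbon of 9–12, the methyl-bearing carbon made in step 6 in 12–20).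

**Step 1**
Reactants: 1 (R)-4-(TBS-oxy)cyclopent-2-en-1-one; 2 5-bromo-2-methylpent-2-ene
Product: 4 (R)-4-(TBS-oxy)-3-(4-methylpent-3-en-1-yl)cyclopent-2-en-1-one, via trans enol silane 3 (not isolated)
Conditions: 2, Mg, THF; CuBr·SMe2 (cat.), TMSCl, DMPU, THF, −78 °C; then Pd(OAc)2 (cat.), O2, DMSO, 25 °C
Reagents that add atoms: none
Why: Copper-catalysed conjugate addition of the Grignard reagent occurs anti to the silyloxy group and is trapped as enol silane 3, and Saegusa–Ito oxidation (syn β-hydride elimination) then restores the enone with the side chain on C-3, leaving the silyloxy stereocentre untouched and erasing the transient one.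

**Step 2**
Reactants: 4 (R)-4-(TBS-oxy)-3-(4-methylpent-3-en-1-yl)cyclopent-2-en-1-one
Product: 6 (3S,4R)-4-(TBS-oxy)-3-methyl-3-(4-methylpent-3-en-1-yl)cyclopentan-1-one, via enol silane 5 (not isolated)
Conditions: Me2CuLi (from MeLi, CuI), TMSCl, Et2O/THF, −78 to −40 °C; then citric acid, MeOH, 0 °C
Reagents that add atoms: lithium dimethylcuprate, [Li+].C[Cu-]C
Why: TMSCl-accelerated cuprate conjugate addition to the β,β-disubstituted enone should deliver methyl anti to the neighbouring silyloxy group, so the existing stereocentre sets the quaternary carbon (future C-1), and mild acid hydrolyses the enol silane without β-elimination.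

**Step 3**
Reactants: 6 (3S,4R)-4-(TBS-oxy)-3-methyl-3-(4-methylpent-3-en-1-yl)cyclopentan-1-one
Product: 8 (S)-3-(TBS-oxy)-4-methyl-4-(4-methylpent-3-en-1-yl)cyclopent-2-en-1-one, via enol silane 7 (not isolated)
Conditions: TMSOTf, Et3N, CH2Cl2, −78 to 0 °C; then Pd(OAc)2 (cat.), O2, DMSO, 40 °C
Reagents that add atoms: none
Why: Saegusa–Ito oxidation: only the enol silane formed towards C-5 carries a β-hydrogen (on the silyloxy carbon), so syn β-hydride elimination should give the 3-silyloxy enone with the silyl group regiospecifically on the oxygen next to the quaternary carbon, while the enol silane towards C-2 cannot eliminate and returns 6; the relay stereocentre is erased.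

**Step 4**
Reactants: 8 (S)-3-(TBS-oxy)-4-methyl-4-(4-methylpent-3-en-1-yl)cyclopent-2-en-1-one
Product: 9 (4S)-3-(TBS-oxy)-4-[2-(3,3-dimethyloxiran-2-yl)ethyl]-4-methylcyclopent-2-en-1-one (both oxirane epimers)
Conditions: mCPBA, NaHCO3, CH2Cl2, 0 °C
Reagents that add atoms: mCPBA (3-chloroperoxybenzoic acid), OOC(=O)c1cccc(Cl)c1
Why: Prilezhaev epoxidation should take the electron-rich trisubstituted side-chain alkene in preference to the push–pull enone C=C, masking an alkene that would otherwise add intramolecularly to the excited enone; the oxirane carbon configuration is immaterial because it becomes a carbonyl carbon in step 7.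

**Step 5**
Reactants: 9 (4S)-3-(TBS-oxy)-4-[2-(3,3-dimethyloxiran-2-yl)ethyl]-4-methylcyclopent-2-en-1-one; 10 propa-1,2-diene (allene)
Product: 11 (4S)-5-(TBS-oxy)-4-[2-(3,3-dimethyloxiran-2-yl)ethyl]-4-methyl-7-methylidene-cis-bicyclo[3.2.0]heptan-2-one (both cis ring-fusion diastereomers)
Conditions: hν (medium-pressure Hg lamp, Pyrex filter), allene (excess), CH2Cl2, −78 °C
Reagents that add atoms: none
Why: The triplet 3-silyloxy enone adds to allene stepwise: bonding of the enone α-carbon (C-2 of 9) to the central allene carbon gives a triplet 1,4-biradical (a 2-substituted allyl radical and a tertiary α-silyloxy radical at C-3), which after spin inversion closes at the allyl terminus, so both new σ-bonds, the future C7–C8 and C9–C10 bonds of the target, arise in one photochemical operation. The closest known reaction type is the enone–allene [2+2] photocycloaddition used in de Mayo ring expansions of enol derivatives of 1,3-diketones. The one ring closed is the cyclobutane, formed by radical–radical combination of the 1,4-biradical and necessarily cis-fused to the cyclopentanone. The two new stereocentres (C-1 and C-5 of 11) are fixed relative to each other by that cis fusion; their orientation relative to the quaternary carbon is not controlled and need not be, because both are erased in step 8. The selectivity that matters is regiochemical (central allene carbon to the enone α-carbon, head-to-head): it is secured by allyl-radical formation and by the radical-stabilising silyloxy group on the β-carbon, and the position of that silyl group, fixed in step 3, defines which carbonyl of the latent 1,3-dione acts as the enone carbonyl. Chemoselectivity is secured by the removal of the side-chain alkene in step 4, the oxirane being photochemically inert.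

**Step 6**
Reactants: 11 (4S)-5-(TBS-oxy)-4-[2-(3,3-dimethyloxiran-2-yl)ethyl]-4-methyl-7-methylidene-cis-bicyclo[3.2.0]heptan-2-one
Product: 12 (4S)-5-(TBS-oxy)-4-[2-(3,3-dimethyloxiran-2-yl)ethyl]-4,7-dimethyl-cis-bicyclo[3.2.0]heptan-2-one (C-7 epimers)
Conditions: H2 (1 atm), Pd/C, EtOAc, 23 °C
Reagents that add atoms: none
Why: Heterogeneous hydrogenation saturates the exocyclic methylene before ring expansion, so that no double bond can migrate between the two ketones under the basic conditions of step 8; the new C-7 stereocentre is immaterial because that carbon (C-8 of the daucane) becomes sp2 again in step 11.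

**Step 7**
Reactants: 12 (4S)-5-(TBS-oxy)-4-[2-(3,3-dimethyloxiran-2-yl)ethyl]-4,7-dimethyl-cis-bicyclo[3.2.0]heptan-2-one
Product: 13 (4S)-5-(TBS-oxy)-4,7-dimethyl-4-(4-methyl-3-oxopentyl)-cis-bicyclo[3.2.0]heptan-2-one
Conditions: BF3·OEt2, CH2Cl2, −78 °C
Reagents that add atoms: none
Why: Meinwald rearrangement: the Lewis acid opens the oxirane at its tertiary carbon and a 1,2-hydride shift should give the isopropyl ketone, the hindered silyl ether and the ring ketone being inert at −78 °C.

**Step 8**
Reactants: 13 (4S)-5-(TBS-oxy)-4,7-dimethyl-4-(4-methyl-3-oxopentyl)-cis-bicyclo[3.2.0]heptan-2-one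
Product: 16 4β-hydroxy-trans-daucane-6,10-dione (C-8 epimers), via cyclobutanol 14 (not isolated), via triketone 15 (not isolated)
Conditions: TBAF, THF, 0 °C; then K2CO3, MeOH, 23 °C (equilibrating)
Reagents that add atoms: none
Why: Fluoride unmasks cyclobutanol 14, whose alkoxide undergoes strain-releasing retro-aldol cleavage of the C1–C5 bond (de Mayo fragmentation) to the seven-membered 1,4-dione 15, and under equilibrating base the C-5 enolate of the unhindered C-6 ketone adds reversibly to the side-chain ketone (aldol, five-membered ring A) and should settle in the most stable ketol, trans-fused with the hydroxyl cis to and hydrogen-bonded with the C-6 carbonyl and the isopropyl group anti to both C-6 and the angular methyl, which fixes C-4 and C-5.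

**Step 9**
Reactants: 16 4β-hydroxy-trans-daucane-6,10-dione
Product: 17 4β,6α-dihydroxy-trans-daucan-10-one
Conditions: Me4NBH(OAc)3, MeCN/AcOH (1:1), −25 °C
Reagents that add atoms: none
Why: Evans–Saksena reduction: the C-4 hydroxyl binds boron and delivers hydride intramolecularly to the β face of the C-6 ketone, which should give the anti (6α) alcohol, while the C-10 ketone, which has no β-hydroxyl, is not reduced.

**Step 10**
Reactants: 17 4β,6α-dihydroxy-trans-daucan-10-one
Product: 18 4β-hydroxy-10-oxo-trans-daucan-6α-yl 3-methylbutanoate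
Conditions: isovaleric anhydride, DMAP (cat.), Et3N, CH2Cl2, 0 to 23 °C
Reagents that add atoms: isovaleric (3-methylbutanoic) anhydride, CC(C)CC(=O)OC(=O)CC(C)C
Why: DMAP-catalysed (Steglich-type) acylation should take the only secondary alcohol, the tertiary C-4 hydroxyl being unreactive.

**Step 11**
Reactants: 18 4β-hydroxy-10-oxo-trans-daucan-6α-yl 3-methylbutanoate
Product: 21 4β-hydroxy-10-oxo-trans-dauc-8-en-6α-yl 3-methylbutanoate, via bis-silyl enol ether 19 (not isolated), via O-silyl enone 20 (not isolated)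
Conditions: TMSOTf, Et3N, CH2Cl2, 0 °C; then Pd(OAc)2 (cat.), O2, DMSO, 40 °C; then 1 M HCl, THF, 0 °C
Reagents that add atoms: none
Why: Saegusa–Ito oxidation: the C-10 ketone can enolise only towards C-9, so dehydrogenation should give the 8-en-10-one regiospecifically and erase the C-8 stereocentre, and the acidic work-up frees the tertiary hydroxyl that is silylated in passing.

**Step 12**
Reactants: 21 4β-hydroxy-10-oxo-trans-dauc-8-en-6α-yl 3-methylbutanoate
Product: 22 4β,10β-dihydroxy-trans-dauc-8-en-6α-yl 3-methylbutanoate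
Conditions: NaBH4, CeCl3·7H2O, MeOH, −78 °C
Reagents that add atoms: none
Why: Luche 1,2-reduction: hydride should enter the enone carbonyl from the α face, anti to the axial angular methyl on the adjacent quaternary C-1, giving the equatorial 10β-alcohol without touching the ester.

**Step 13**
Reactants: 22 4β,10β-dihydroxy-trans-dauc-8-en-6α-yl 3-methylbutanoate
Product: 23 10α-(chloroacetoxy)-4β-hydroxy-trans-dauc-8-en-6α-yl 3-methylbutanoate
Conditions: ClCH2CO2H, PPh3, DIAD, toluene/THF, 0 to 23 °C
Reagents that add atoms: chloroacetic acid, OC(=O)CCl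
Why: Mitsunobu reaction: the allylic oxyphosphonium should be displaced with inversion by chloroacetate arriving along the unhindered α-axial path (the path the hydride took), setting the 10α-oxygen; the tertiary alcohol cannot be activated.

**Step 14**
Reactants: 23 10α-(chloroacetoxy)-4β-hydroxy-trans-dauc-8-en-6α-yl 3-methylbutanoate
Product: 24 4β,10α-dihydroxy-trans-dauc-8-en-6α-yl 3-methylbutanoate
Conditions: K2CO3 (cat.), MeOH, 0 °C
Reagents that add atoms: none
Why: Transesterification: the activated chloroacetate is methanolysed far faster than the hindered isovalerate, so only the C-10 hydroxyl should be released and no stereocentre is touched.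

**Step 15**
Reactants: 24 4β,10α-dihydroxy-trans-dauc-8-en-6α-yl 3-methylbutanoate
Product: 25 8α,9α-epoxy-4β,10α-dihydroxy-trans-daucan-6α-yl 3-methylbutanoate
Conditions: VO(acac)2 (cat.), t-BuOOH, CH2Cl2, 0 to 23 °C
Reagents that add atoms: tert-butyl hydroperoxide, CC(C)(C)OO
Why: Vanadium-catalysed hydroxyl-directed epoxidation delivers oxygen from the alkoxide-bound metal to the alkene face syn to the allylic 10α-hydroxyl, which should give the 8α,9α-epoxide (cis-epoxy alcohol).

**Step 16**
Reactants: 25 8α,9α-epoxy-4β,10α-dihydroxy-trans-daucan-6α-yl 3-methylbutanoate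
Product: 26 10α-acetoxy-8α,9α-epoxy-4β-hydroxy-trans-daucan-6α-yl 3-methylbutanoate (target)
Conditions: Ac2O, DMAP (cat.), pyridine, CH2Cl2, 23 °C
Reagents that add atoms: acetic anhydride, CC(=O)OC(C)=O
Why: Nucleophile-catalysed acetylation of the secondary hydroxyl with retention, the hindered tertiary C-4 hydroxyl remaining free, should complete the target.

**Compound list**

1 | (R)-4-(TBS-oxy)cyclopent-2-en-1-one | O=C1C=C[C@H](O[Si](C)(C)C(C)(C)C)C1 | starting material
2 | 5-bromo-2-methylpent-2-ene | CC(C)=CCCBr | starting material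
3 | (3R,4R)-4-(TBS-oxy)-3-(4-methylpent-3-en-1-yl)-1-(TMS-oxy)cyclopent-1-ene | C[Si](C)(C)OC1=C[C@@H](CCC=C(C)C)[C@H](O[Si](C)(C)C(C)(C)C)C1 | intermediate
4 | (R)-4-(TBS-oxy)-3-(4-methylpent-3-en-1-yl)cyclopent-2-en-1-one | O=C1C=C(CCC=C(C)C)[C@H](O[Si](C)(C)C(C)(C)C)C1 | intermediate
5 | (3S,4R)-4-(TBS-oxy)-3-methyl-3-(4-methylpent-3-en-1-yl)-1-(TMS-oxy)cyclopent-1-ene | C[Si](C)(C)OC1=C[C@](C)(CCC=C(C)C)[C@H](O[Si](C)(C)C(C)(C)C)C1 | intermediate
6 | (3S,4R)-4-(TBS-oxy)-3-methyl-3-(4-methylpent-3-en-1-yl)cyclopentan-1-one | O=C1C[C@](C)(CCC=C(C)C)[C@H](O[Si](C)(C)C(C)(C)C)C1 | intermediate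
7 | (3R,4S)-3-(TBS-oxy)-4-methyl-4-(4-methylpent-3-en-1-yl)-1-(TMS-oxy)cyclopent-1-ene | C[Si](C)(C)OC1=C[C@@H](O[Si](C)(C)C(C)(C)C)[C@@](C)(CCC=C(C)C)C1 | intermediate
8 | (S)-3-(TBS-oxy)-4-methyl-4-(4-methylpent-3-en-1-yl)cyclopent-2-en-1-one | O=C1C=C(O[Si](C)(C)C(C)(C)C)[C@@](C)(CCC=C(C)C)C1 | intermediate
9 | (4S)-3-(TBS-oxy)-4-[2-(3,3-dimethyloxiran-2-yl)ethyl]-4-methylcyclopent-2-en-1-one | O=C1C=C(O[Si](C)(C)C(C)(C)C)[C@@](C)(CCC2OC2(C)C)C1 | intermediate
10 | propa-1,2-diene (allene) | C=C=C | starting material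
11 | (4S)-5-(TBS-oxy)-4-[2-(3,3-dimethyloxiran-2-yl)ethyl]-4-methyl-7-methylidene-cis-bicyclo[3.2.0]heptan-2-one | O=C1C[C@](C)(CCC3OC3(C)C)[C@@]2(O[Si](C)(C)C(C)(C)C)CC(=C)[C@@H]12 | intermediate
12 | (4S)-5-(TBS-oxy)-4-[2-(3,3-dimethyloxiran-2-yl)ethyl]-4,7-dimethyl-cis-bicyclo[3.2.0]heptan-2-one | O=C1C[C@](C)(CCC3OC3(C)C)[C@@]2(O[Si](C)(C)C(C)(C)C)CC(C)[C@@H]12 | intermediate
13 | (4S)-5-(TBS-oxy)-4,7-dimethyl-4-(4-methyl-3-oxopentyl)-cis-bicyclo[3.2.0]heptan-2-one | O=C1C[C@](C)(CCC(=O)C(C)C)[C@@]2(O[Si](C)(C)C(C)(C)C)CC(C)[C@@H]12 | intermediate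
14 | (4S)-5-hydroxy-4,7-dimethyl-4-(4-methyl-3-oxopentyl)-cis-bicyclo[3.2.0]heptan-2-one | O=C1C[C@](C)(CCC(=O)C(C)C)[C@@]2(O)CC(C)[C@@H]12 | intermediate
15 | (2S)-2,6-dimethyl-2-(4-methyl-3-oxopentyl)cycloheptane-1,4-dione | O=C1CC(C)CC(=O)C[C@]1(C)CCC(=O)C(C)C | intermediate
16 | 4β-hydroxy-trans-daucane-6,10-dione (1S,4R,5R) | O=C1CC(C)CC(=O)[C@@H]2[C@]1(C)CC[C@@]2(O)C(C)C | intermediate
17 | 4β,6α-dihydroxy-trans-daucan-10-one (1S,4R,5S,6S) | O=C1CC(C)C[C@H](O)[C@@H]2[C@]1(C)CC[C@@]2(O)C(C)C | intermediate
18 | 4β-hydroxy-10-oxo-trans-daucan-6α-yl 3-methylbutanoate | O=C1CC(C)C[C@H](OC(=O)CC(C)C)[C@@H]2[C@]1(C)CC[C@@]2(O)C(C)C | intermediate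
19 | 4β,10-bis(TMS-oxy)-trans-dauc-9-en-6α-yl 3-methylbutanoate | C[Si](C)(C)OC1=CC(C)C[C@H](OC(=O)CC(C)C)[C@@H]2[C@]1(C)CC[C@@]2(O[Si](C)(C)C)C(C)C | intermediate
20 | 10-oxo-4β-(TMS-oxy)-trans-dauc-8-en-6α-yl 3-methylbutanoate | O=C1C=C(C)C[C@H](OC(=O)CC(C)C)[C@@H]2[C@]1(C)CC[C@@]2(O[Si](C)(C)C)C(C)C | intermediate
21 | 4β-hydroxy-10-oxo-trans-dauc-8-en-6α-yl 3-methylbutanoate | O=C1C=C(C)C[C@H](OC(=O)CC(C)C)[C@@H]2[C@]1(C)CC[C@@]2(O)C(C)C | intermediate
22 | 4β,10β-dihydroxy-trans-dauc-8-en-6α-yl 3-methylbutanoate (10S) | O[C@H]1C=C(C)C[C@H](OC(=O)CC(C)C)[C@@H]2[C@]1(C)CC[C@@]2(O)C(C)C | intermediate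
23 | 10α-(chloroacetoxy)-4β-hydroxy-trans-dauc-8-en-6α-yl 3-methylbutanoate | O=C(CCl)O[C@@H]1C=C(C)C[C@H](OC(=O)CC(C)C)[C@@H]2[C@]1(C)CC[C@@]2(O)C(C)C | intermediate
24 | 4β,10α-dihydroxy-trans-dauc-8-en-6α-yl 3-methylbutanoate (10R) | O[C@@H]1C=C(C)C[C@H](OC(=O)CC(C)C)[C@@H]2[C@]1(C)CC[C@@]2(O)C(C)C | intermediate
25 | 8α,9α-epoxy-4β,10α-dihydroxy-trans-daucan-6α-yl 3-methylbutanoate | O[C@@H]1[C@@H]2O[C@]2(C)C[C@H](OC(=O)CC(C)C)[C@@H]2[C@]1(C)CC[C@@]2(O)C(C)C | intermediate
26 | (1S,4R,5S,6S,8R,9S,10S)-10-acetoxy-8,9-epoxy-4-hydroxydaucan-6-yl 3-methylbutanoate | CC(=O)O[C@@H]1[C@@H]2O[C@]2(C)C[C@H](OC(=O)CC(C)C)[C@@H]2[C@]1(C)CC[C@@]2(O)C(C)C | target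

**Totals**

Total steps: 16. Longest linear sequence: 16 steps (from 1).

**Steps most likely to fail**

1. Step 8. What may go wrong: under equilibration the ring closure may leak through the C-9 enolate of the C-10 ketone (bridged ketol) or through the side-chain enolate; equilibration may stop short of the required C-4/C-5 configuration; the ketol may dehydrate. Fallback: ring A is closed before the fragmentation, on the rigid five-membered ring, setting out from 13. Aldol condensation (KOH, MeOH) should give the tricyclic enone F1, since only C-3 can enolise without a bridgehead cyclobutene enolate and dehydration is the irreversible exit. Nucleophilic epoxidation (H2O2, NaOH, MeOH) should give epoxy ketone F2, in which the cis fusion of two five-membered rings forces the oxirane oxygen onto the face of the angular methyl. SmI2 (THF/MeOH, −78 °C) cleaves the Cα–O bond to ketol F3, with the C-4 oxygen already β. TBAF then fragments F3 to the cis-fused ketol F4, which needs only epimerisation at C-5 (K2CO3, MeOH; relief of the cis isopropyl/acyl interaction) to come back to the route at 16.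

2. Step 13. What may go wrong: the invertive displacement at the allylic carbon next to the quaternary centre may lose to elimination (8,10-diene) or to allylic transposition. Fallback: C-10 is set by an epoxide-controlled reduction instead of a substitution, setting out from 22. TBSCl/imidazole gives the 10β-silyl ether F5. mCPBA should epoxidise anti to the bulky silyloxy group to give the 8α,9α-epoxide F6. TBAF gives the trans-epoxy alcohol F7, and Dess–Martin periodinane gives epoxy ketone F8. NaBH4/CeCl3 reduction, with hydride entering anti to the oxirane C–O bond, should give the cis-epoxy alcohol and so comes back to the route at 25.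

3. Step 2. What may go wrong: sluggish 1,4-addition at the fully substituted β-carbon next to the silyloxy group, with competing 1,2-addition or reductive loss of the silyloxy group. Fallback: the quaternary centre is set by a catalyst and the oxygen is added afterwards, setting out from 2. The Grignard reagent of 2 adds to commercial 3-ethoxycyclopent-2-en-1-one, and acid work-up gives enone F9. Copper-catalysed asymmetric conjugate addition of Me3Al (Cu(OTf)2, chiral N-heterocyclic carbene ligand) should give the (R)-ketone F10. IBX dehydrogenation, possible only away from the quaternary carbon, gives enone F11. β-Borylation (B2pin2, CuCl, NaOtBu, MeOH) gives boronate F12, which NaBO3 oxidises to β-hydroxy ketone F13. TBSCl/imidazole gives 6 together with its C-4 epimer F14, and both converge under the conditions of step 3, coming back to the route at 8.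

**Further compounds**

F1 | step 8 | tricyclic enone from 13 (ring A closed, C4=C5 conjugated to the C-6 ketone, cyclobutane and silyl ether intact) | O=C1C2=C(C(C)C)CC[C@]2(C)[C@@]3(O[Si](C)(C)C(C)(C)C)CC(C)[C@@H]13
F2 | step 8 | 4,5-epoxide of F1 (oxirane oxygen cis to the angular methyl) | O=C1[C@]23O[C@@]2(C(C)C)CC[C@]3(C)[C@@]4(O[Si](C)(C)C(C)(C)C)CC(C)[C@@H]14
F3 | step 8 | tricyclic ketol (4β-hydroxyl, cis-fused five-membered rings, cyclobutane and silyl ether intact) | O=C1[C@@H]2[C@](O)(C(C)C)CC[C@]2(C)[C@@]3(O[Si](C)(C)C(C)(C)C)CC(C)[C@@H]13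
F4 | step 8 | 4β-hydroxy-cis-daucane-6,10-dione (5-epimer of 16) | O=C1CC(C)CC(=O)[C@H]2[C@]1(C)CC[C@@]2(O)C(C)C
F5 | step 13 | 4β-hydroxy-10β-(TBS-oxy)-trans-dauc-8-en-6α-yl 3-methylbutanoate | CC(C)(C)[Si](C)(C)O[C@H]1C=C(C)C[C@H](OC(=O)CC(C)C)[C@@H]2[C@]1(C)CC[C@@]2(O)C(C)C
F6 | step 13 | 8α,9α-epoxy-4β-hydroxy-10β-(TBS-oxy)-trans-daucan-6α-yl 3-methylbutanoate | CC(C)(C)[Si](C)(C)O[C@H]1[C@@H]2O[C@]2(C)C[C@H](OC(=O)CC(C)C)[C@@H]2[C@]1(C)CC[C@@]2(O)C(C)C
F7 | step 13 | 8α,9α-epoxy-4β,10β-dihydroxy-trans-daucan-6α-yl 3-methylbutanoate | O[C@H]1[C@@H]2O[C@]2(C)C[C@H](OC(=O)CC(C)C)[C@@H]2[C@]1(C)CC[C@@]2(O)C(C)C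
F8 | step 13 | 8α,9α-epoxy-4β-hydroxy-10-oxo-trans-daucan-6α-yl 3-methylbutanoate | O=C1[C@@H]2O[C@]2(C)C[C@H](OC(=O)CC(C)C)[C@@H]2[C@]1(C)CC[C@@]2(O)C(C)C
F9 | step 2 | 3-(4-methylpent-3-en-1-yl)cyclopent-2-en-1-one | O=C1C=C(CCC=C(C)C)CC1
F10 | step 2 | (R)-3-methyl-3-(4-methylpent-3-en-1-yl)cyclopentan-1-one | O=C1C[C@](C)(CCC=C(C)C)CC1
F11 | step 2 | (S)-4-methyl-4-(4-methylpent-3-en-1-yl)cyclopent-2-en-1-one | O=C1C=C[C@@](C)(CCC=C(C)C)C1
F12 | step 2 | (4S)-4-methyl-4-(4-methylpent-3-en-1-yl)-3-(4,4,5,5-tetramethyl-1,3,2-dioxaborolan-2-yl)cyclopentan-1-one | O=C1CC(B2OC(C)(C)C(C)(C)O2)[C@@](C)(CCC=C(C)C)C1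
F13 | step 2 | (4S)-3-hydroxy-4-methyl-4-(4-methylpent-3-en-1-yl)cyclopentan-1-one | O=C1CC(O)[C@@](C)(CCC=C(C)C)C1
F14 | step 2 | (3S,4S)-4-(TBS-oxy)-3-methyl-3-(4-methylpent-3-en-1-yl)cyclopentan-1-one (C-4 epimer of 6) | O=C1C[C@](C)(CCC=C(C)C)[C@@H](O[Si](C)(C)C(C)(C)C)C1
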